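**Plan** (labdane numbering: ring A = C1–C5 and C10, ring B = C5–C10, C19 = carboxyl on C4, C20 = methyl on C10, C17 = methylene on C8)

Cuts, in retrosynthetic order: the C15–O acyl bond (palmitoyl chloride); C11–C12 (C11 sulfone anion plus an E-configured C12–C15 allylic bromide); C7–C8 and C9–C10 of ring B; the C5–C6 vinyl bond and the two C–CH3 bonds at C4 and C10.
Enabling feature: ring B holds quaternary C10 next to C5 and the adjacent pair C8 (bearing C17) and C9 (bearing C11), so as a cyclohexadiene it is the [4+2] adduct of a ring A diene C10=C5–C6=C7 and an alkyne C8≡C9 carrying C17 and an ester as C11.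
Forward order: ring A is bought as a cyclohexanone β-keto ester and given the C4 methyl, the C10 methyl and the C5 vinyl group; ring B is closed by the cycloaddition; C5=C6 is hydrogenated and the ester deconjugated to the 8(17)-ene; C11 becomes a sulfone, the C12–C15 unit is attached, and the palmitate goes on last.
Stereochemistry: C4 from a catalytic asymmetric methylation; C10 from the diene face anti to the C4 ester; C5 from hydrogenation anti to the C20 methyl and C19 ester; C9 from α-face protonation of a photodienol; 13E from an E-selective allylic oxidation of a prenyl ether.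

Key step: step 5

Assumption: in step 1 the antipode of the spiro ammonium catalyst is the one that delivers (S)-2; the sense of induction would be read from the optical rotation of 2 and does not alter the chemistry.

**Route**

Step 1
Reactants: 1 tert-butyl 2-oxocyclohexane-1-carboxylate
Product: 2 tert-butyl (1S)-1-methyl-2-oxocyclohexane-1-carboxylate
Conditions: MeI, CsOH·H2O, toluene, −40 °C, 2 mol% chiral N-spiro bis(binaphthyl)ammonium bromide with 3,5-(CF3)2C6H3 groups at the 3,3′ positions
Reagents that add atoms: iodomethane CI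
Why: Asymmetric phase-transfer alkylation of a cyclic β-keto tert-butyl ester, in which the enolate is methylated inside a tight ion pair with the chiral ammonium cation that shields one enolate face and should set the quaternary centre (the later C4) as S.

Step 2
Reactants: 2 tert-butyl (1S)-1-methyl-2-oxocyclohexane-1-carboxylate
Product: 4 tert-butyl (1S)-1,3-dimethyl-2-oxocyclohexane-1-carboxylate (both C3 epimers), via lithium enolate 3 (not isolated)
Conditions: LiN(iPr)2, THF, −78 °C; MeI, −78 to 0 °C
Reagents that add atoms: iodomethane CI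
Why: Ketone enolate alkylation whose regiochemistry is fixed because only C3 carries α-hydrogens (C1 is quaternary); the C3 configuration is irrelevant since this carbon becomes sp2 in step 3.

Step 3
Reactants: 4 tert-butyl (1S)-1,3-dimethyl-2-oxocyclohexane-1-carboxylate
Product: 6 tert-butyl (1S)-1,3-dimethyl-2-{[(trifluoromethyl)sulfonyl]oxy}cyclohex-2-ene-1-carboxylate, via potassium enolate 5 (not isolated)
Conditions: KN(SiMe3)2, THF, −78 °C; PhNTf2, −78 °C to rt
Reagents that add atoms: N-phenylbis(trifluoromethanesulfonimide) O=S(=O)(N(c1ccccc1)S(=O)(=O)C(F)(F)F)C(F)(F)F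
Why: O-sulfonylation of the only possible enolate gives the tetrasubstituted enol triflate, as is routine for 2,2,6-trisubstituted cyclohexanones; the quaternary centre is untouched.

Step 4
Reactants: 6 tert-butyl (1S)-1,3-dimethyl-2-{[(trifluoromethyl)sulfonyl]oxy}cyclohex-2-ene-1-carboxylate; 7 tributyl(vinyl)stannane
Product: 8 tert-butyl (1S)-2-ethenyl-1,3-dimethylcyclohex-2-ene-1-carboxylate
Conditions: Pd(PPh3)4 (5 mol%), LiCl, THF, reflux
Reagents that add atoms: none
Why: Stille coupling of a hindered enol triflate at zerovalent palladium, with LiCl to assist the triflate, as known for the 2,6,6-trimethylcyclohexenyl triflate.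

Step 5
Reactants: 8 tert-butyl (1S)-2-ethenyl-1,3-dimethylcyclohex-2-ene-1-carboxylate; 9 methyl but-2-ynoate
Product: 10 19-tert-butyl 11-methyl (4S,10S)-12,13,14,15,16-pentanorlabda-5,8-diene-11,19-dioate (C20 methyl cis to the C19 ester)
Conditions: 9 (6 equiv), BHT (2 mol%), neat, base-washed sealed tube, 150 °C, 48 h
Reagents that add atoms: none
Why: A concerted but asynchronous thermal [4+2] cycloaddition joins the s-cis diene C10=C5–C6=C7 of 8 to the triple bond of 9, the closest known case being the addition of acetylenic esters to 1-vinyl-2,6,6-trimethylcyclohexene that gives drimane bicycles. Ring B is closed intermolecularly as a six-membered ring through the two new bonds C7–C8 and C9–C10, and the product is a 1,4-cyclohexadiene (C5=C6, C8=C9) that cannot aromatise because C10 is quaternary. The regiochemistry follows the polarity of the partners: the unsubstituted terminus C7, with the larger HOMO coefficient and no steric load, bonds ahead to the β-carbon of the ynoate (C8, carrying C17), and the fully substituted C10 closes on the α-carbon (C9, carrying the ester C11). C10 is the only new stereocentre and is controlled by C4: with the tert-butyl ester pseudoaxial (which relieves allylic strain against H-6 of the planar diene) the alkyne should add to the opposite face, which also places the flat ester and not a methyl group in the developing 1,3-diaxial contact with the C20 methyl, so that C20 ends cis to C19. The step therefore needs regio- and facial selectivity; the first rests on the electronic bias reinforced by the steric demand at C10, the second on the difference between CO2tBu and CH3 at the stereocentre next to the diene.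

Step 6
Reactants: 10 19-tert-butyl 11-methyl (4S,10S)-12,13,14,15,16-pentanorlabda-5,8-diene-11,19-dioate
Product: 11 19-tert-butyl 11-methyl (4S,5R,10S)-12,13,14,15,16-pentanorlabd-8-ene-11,19-dioate (trans ring fusion)
Conditions: H2 (4 atm), 10% Pd/C, EtOAc, rt
Reagents that add atoms: none
Why: Heterogeneous catalytic hydrogenation takes the trisubstituted C5=C6 bond and leaves the tetrasubstituted, ester-conjugated C8=C9 bond; hydrogen is delivered on the α face, opposite the β-oriented C20 methyl and C19 ester, which sets 5α-H and the trans fusion.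

Step 7
Reactants: 11 19-tert-butyl 11-methyl (4S,5R,10S)-12,13,14,15,16-pentanorlabd-8-ene-11,19-dioate
Product: 13 19-tert-butyl 11-methyl (4S,5R,9S,10S)-12,13,14,15,16-pentanorlabd-8(17)-ene-11,19-dioate, via photodienol 12 (not isolated)
Conditions: hν (254 nm, quartz), 1,2-dimethylimidazole (10 mol%), degassed Et2O, rt
Reagents that add atoms: none
Why: Photochemical deconjugation of an α,β-unsaturated ester, in which the excited enoate takes a hydrogen from the cis γ-methyl C17 by a 1,5-shift to give dienol 12 and base-mediated ketonisation protonates C9 on the α face, anti to the neighbouring axial C20 methyl, setting 9α-H with an equatorial ester and the 8(17)-methylene.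

Step 8
Reactants: 13 19-tert-butyl 11-methyl (4S,5R,9S,10S)-12,13,14,15,16-pentanorlabd-8(17)-ene-11,19-dioate
Product: 14 tert-butyl (4S,5R,9S,10S)-11-hydroxy-12,13,14,15,16-pentanorlabd-8(17)-en-19-oate
Conditions: iBu2AlH (2.5 equiv), CH2Cl2, −78 to 0 °C; aq. potassium sodium tartrate
Reagents that add atoms: none
Why: Hydride reduction of the methyl ester to the primary alcohol, selective because the C19 tert-butyl ester sits on an axial quaternary carbon and is far more hindered, and non-basic so that C9 is not epimerised and the alkene does not move back into conjugation.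

Step 9
Reactants: 14 tert-butyl (4S,5R,9S,10S)-11-hydroxy-12,13,14,15,16-pentanorlabd-8(17)-en-19-oate
Product: 15 tert-butyl (4S,5R,9S,10S)-11-(phenylsulfanyl)-12,13,14,15,16-pentanorlabd-8(17)-en-19-oate
Conditions: PhSSPh, n-Bu3P, pyridine, rt to 50 °C
Reagents that add atoms: diphenyl disulfide c1ccc(cc1)SSc1ccccc1
Why: Phosphine–disulfide redox condensation (Hata reaction), in which thiophenolate displaces the alkoxyphosphonium of the primary alcohol by SN2 at C11 without touching C9.

Step 10
Reactants: 15 tert-butyl (4S,5R,9S,10S)-11-(phenylsulfanyl)-12,13,14,15,16-pentanorlabd-8(17)-en-19-oate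
Product: 16 tert-butyl (4S,5R,9S,10S)-11-(phenylsulfonyl)-12,13,14,15,16-pentanorlabd-8(17)-en-19-oate
Conditions: 30% H2O2, (NH4)6Mo7O24·4H2O (cat.), EtOH, 0 °C to rt
Reagents that add atoms: hydrogen peroxide OO
Why: Molybdate-catalysed peroxide oxidation of sulfide to sulfone, which is much faster than epoxidation of the 1,1-disubstituted alkene.

Step 11
Reactants: 17 3-methylbut-2-en-1-ol
Product: 18 tert-butyldimethyl[(3-methylbut-2-en-1-yl)oxy]silane
Conditions: TBSCl, imidazole, DMF, rt
Reagents that add atoms: tert-butyldimethylsilyl chloride CC(C)(C)[Si](C)(C)Cl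
Why: Standard silylation of a primary alcohol.

Step 12
Reactants: 18 tert-butyldimethyl[(3-methylbut-2-en-1-yl)oxy]silane
Product: 19 (2E)-4-[(tert-butyldimethylsilyl)oxy]-2-methylbut-2-en-1-ol
Conditions: SeO2 (0.5 equiv), t-BuOOH, salicylic acid (cat.), CH2Cl2, rt
Reagents that add atoms: tert-butyl hydroperoxide CC(C)(C)OO
Why: Riley allylic oxidation (ene reaction, then [2,3]-sigmatropic shift) hydroxylates the methyl group trans to the CH2OTBS chain, which fixes the later 13E geometry.

Step 13
Reactants: 19 (2E)-4-[(tert-butyldimethylsilyl)oxy]-2-methylbut-2-en-1-ol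
Product: 20 {[(2E)-4-bromo-3-methylbut-2-en-1-yl]oxy}(tert-butyl)dimethylsilane
Conditions: CBr4, PPh3, CH2Cl2, 0 °C
Reagents that add atoms: carbon tetrabromide BrC(Br)(Br)Br
Why: Appel bromination of the primary allylic alcohol by SN2 at the oxyphosphonium, without allylic transposition or loss of the E geometry.

Step 14
Reactants: 16 tert-butyl (4S,5R,9S,10S)-11-(phenylsulfonyl)-12,13,14,15,16-pentanorlabd-8(17)-en-19-oate; 20 {[(2E)-4-bromo-3-methylbut-2-en-1-yl]oxy}(tert-butyl)dimethylsilane
Product: 22 tert-butyl (4S,5R,9S,10S)-15-[(tert-butyldimethylsilyl)oxy]-11-(phenylsulfonyl)labda-8(17),13E-dien-19-oate (both C11 epimers), via lithiated sulfone 21 (not isolated)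
Conditions: n-BuLi, THF–HMPA, −78 °C; 20, −78 to −20 °C
Reagents that add atoms: none
Why: Alkylation of an α-sulfonyl carbanion with a primary allylic bromide (Julia-type coupling) forms C11–C12 by SN2 with the E alkene intact; the new C11 centre is formed without control and is erased in step 15.

Step 15
Reactants: 22 tert-butyl (4S,5R,9S,10S)-15-[(tert-butyldimethylsilyl)oxy]-11-(phenylsulfonyl)labda-8(17),13E-dien-19-oate
Product: 23 tert-butyl (4S,5R,9S,10R)-15-[(tert-butyldimethylsilyl)oxy]labda-8(17),13E-dien-19-oate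
Conditions: 6% Na(Hg), Na2HPO4, MeOH–THF, −20 to 0 °C
Reagents that add atoms: none
Why: Reductive desulfonylation by electron transfer from sodium amalgam cleaves the C11–S bond and buffered methanol protonates C11, while the isolated alkenes, the silyl ether and the hindered ester are not reduced.

Step 16
Reactants: 23 tert-butyl (4S,5R,9S,10R)-15-[(tert-butyldimethylsilyl)oxy]labda-8(17),13E-dien-19-oate
Product: 25 (4S,5R,9S,10R)-15-[(tert-butyldimethylsilyl)oxy]labda-8(17),13E-dien-19-oic acid, via trimethylsilyl ester 24 (not isolated)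
Conditions: Me3SiOTf, 2,6-lutidine, CH2Cl2, 0 °C to rt; then pH 5 aqueous buffer
Reagents that add atoms: none
Why: Silyl triflate-mediated cleavage of a tert-butyl ester, in which O-silylation of the carbonyl triggers loss of the tert-butyl cation as isobutene (an alkyl–oxygen fission indifferent to the hindrance at C4) while lutidine keeps the medium non-protic so that the 8(17)-alkene and the allylic silyl ether are spared; the labile silyl ester 24 hydrolyses on work-up.

Step 17
Reactants: 25 (4S,5R,9S,10R)-15-[(tert-butyldimethylsilyl)oxy]labda-8(17),13E-dien-19-oic acid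
Product: 26 (4S,5R,9S,10R)-15-hydroxylabda-8(17),13E-dien-19-oic acid (isocupressic acid)
Conditions: Bu4NF (3 equiv), THF, 0 °C to rt; mildly acidic work-up
Reagents that add atoms: none
Why: Fluoride-induced cleavage of the primary silyl ether, which affects neither a stereocentre nor an alkene.

Step 18
Reactants: 26 (4S,5R,9S,10R)-15-hydroxylabda-8(17),13E-dien-19-oic acid; 27 hexadecanoyl chloride (palmitoyl chloride)
Product: 28 (4S,5R,9S,10R)-15-(hexadecanoyloxy)labda-8(17),13E-dien-19-oic acid
Conditions: 27 (1.1 equiv), pyridine, CH2Cl2, 0 °C; then aq. NaHCO3–THF, rt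
Reagents that add atoms: none
Why: O-acylation of the unhindered primary allylic alcohol by the acid chloride; the tertiary axial C19 acid is a poor nucleophile, and any mixed anhydride it forms should be hydrolysed at the palmitoyl carbonyl in the bicarbonate work-up, returning the free acid.

**Compound list**

1 | tert-butyl 2-oxocyclohexane-1-carboxylate | O=C1CCCCC1C(=O)OC(C)(C)C | starting material
2 | tert-butyl (1S)-1-methyl-2-oxocyclohexane-1-carboxylate | C[C@]1(C(=O)OC(C)(C)C)CCCCC1=O | intermediate
3 | lithium (6S)-6-(tert-butoxycarbonyl)-6-methylcyclohex-1-en-1-olate (enolate of 2, formed in the flask) | C[C@]1(C(=O)OC(C)(C)C)CCCC=C1[O-].[Li+] | intermediate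
4 | tert-butyl (1S)-1,3-dimethyl-2-oxocyclohexane-1-carboxylate (both C3 epimers) | C[C@]1(C(=O)OC(C)(C)C)CCCC(C)C1=O | intermediate
5 | potassium (6S)-6-(tert-butoxycarbonyl)-2,6-dimethylcyclohex-1-en-1-olate (enolate of 4, formed in the flask) | C[C@]1(C(=O)OC(C)(C)C)CCCC(C)=C1[O-].[K+] | intermediate
6 | tert-butyl (1S)-1,3-dimethyl-2-{[(trifluoromethyl)sulfonyl]oxy}cyclohex-2-ene-1-carboxylate | C[C@]1(C(=O)OC(C)(C)C)CCCC(C)=C1OS(=O)(=O)C(F)(F)F | intermediate
7 | tributyl(vinyl)stannane | C=C[Sn](CCCC)(CCCC)CCCC | starting material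
8 | tert-butyl (1S)-2-ethenyl-1,3-dimethylcyclohex-2-ene-1-carboxylate | C[C@]1(C(=O)OC(C)(C)C)CCCC(C)=C1C=C | intermediate
9 | methyl but-2-ynoate | CC#CC(=O)OC | starting material
10 | 19-tert-butyl 11-methyl (4S,10S)-12,13,14,15,16-pentanorlabda-5,8-diene-11,19-dioate | CC1=C(C(=O)OC)[C@@]2(C)CCC[C@](C)(C(=O)OC(C)(C)C)C2=CC1 | intermediate
11 | 19-tert-butyl 11-methyl (4S,5R,10S)-12,13,14,15,16-pentanorlabd-8-ene-11,19-dioate | CC1=C(C(=O)OC)[C@@]2(C)CCC[C@](C)(C(=O)OC(C)(C)C)[C@@H]2CC1 | intermediate
12 | photodienol of 11: tert-butyl 11-hydroxy-11-methoxy-12,13,14,15,16-pentanorlabda-8(17),9(11)-dien-19-oate, OH on the C8 side (formed in the flask) | C=C1CC[C@@H]2[C@](C)(CCC[C@]2(C)C(=O)OC(C)(C)C)/C1=C(\OC)O | intermediate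
13 | 19-tert-butyl 11-methyl (4S,5R,9S,10S)-12,13,14,15,16-pentanorlabd-8(17)-ene-11,19-dioate | C=C1CC[C@@H]2[C@](C)(CCC[C@]2(C)C(=O)OC(C)(C)C)[C@H]1C(=O)OC | intermediate
14 | tert-butyl (4S,5R,9S,10S)-11-hydroxy-12,13,14,15,16-pentanorlabd-8(17)-en-19-oate | C=C1CC[C@@H]2[C@](C)(CCC[C@]2(C)C(=O)OC(C)(C)C)[C@H]1CO | intermediate
15 | tert-butyl (4S,5R,9S,10S)-11-(phenylsulfanyl)-12,13,14,15,16-pentanorlabd-8(17)-en-19-oate | C=C1CC[C@@H]2[C@](C)(CCC[C@]2(C)C(=O)OC(C)(C)C)[C@H]1CSc1ccccc1 | intermediate
16 | tert-butyl (4S,5R,9S,10S)-11-(phenylsulfonyl)-12,13,14,15,16-pentanorlabd-8(17)-en-19-oate | C=C1CC[C@@H]2[C@](C)(CCC[C@]2(C)C(=O)OC(C)(C)C)[C@H]1CS(=O)(=O)c1ccccc1 | intermediate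
17 | 3-methylbut-2-en-1-ol | CC(C)=CCO | starting material
18 | tert-butyldimethyl[(3-methylbut-2-en-1-yl)oxy]silane | CC(C)=CCO[Si](C)(C)C(C)(C)C | intermediate
19 | (2E)-4-[(tert-butyldimethylsilyl)oxy]-2-methylbut-2-en-1-ol | OC/C(C)=C/CO[Si](C)(C)C(C)(C)C | intermediate
20 | {[(2E)-4-bromo-3-methylbut-2-en-1-yl]oxy}(tert-butyl)dimethylsilane | BrC/C(C)=C/CO[Si](C)(C)C(C)(C)C | intermediate
21 | C11-lithiated sulfone of 16 (formed in the flask) | C=C1CC[C@@H]2[C@](C)(CCC[C@]2(C)C(=O)OC(C)(C)C)[C@H]1[CH-]S(=O)(=O)c1ccccc1.[Li+] | intermediate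
22 | tert-butyl (4S,5R,9S,10S)-15-[(tert-butyldimethylsilyl)oxy]-11-(phenylsulfonyl)labda-8(17),13E-dien-19-oate (both C11 epimers) | C=C1CC[C@@H]2[C@](C)(CCC[C@]2(C)C(=O)OC(C)(C)C)[C@H]1C(C/C(C)=C/CO[Si](C)(C)C(C)(C)C)S(=O)(=O)c1ccccc1 | intermediate
23 | tert-butyl (4S,5R,9S,10R)-15-[(tert-butyldimethylsilyl)oxy]labda-8(17),13E-dien-19-oate | C=C1CC[C@@H]2[C@](C)(CCC[C@]2(C)C(=O)OC(C)(C)C)[C@H]1CC/C(C)=C/CO[Si](C)(C)C(C)(C)C | intermediate
24 | trimethylsilyl (4S,5R,9S,10R)-15-[(tert-butyldimethylsilyl)oxy]labda-8(17),13E-dien-19-oate (formed in the flask) | C=C1CC[C@@H]2[C@](C)(CCC[C@]2(C)C(=O)O[Si](C)(C)C)[C@H]1CC/C(C)=C/CO[Si](C)(C)C(C)(C)C | intermediate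
25 | (4S,5R,9S,10R)-15-[(tert-butyldimethylsilyl)oxy]labda-8(17),13E-dien-19-oic acid | C=C1CC[C@@H]2[C@](C)(CCC[C@]2(C)C(=O)O)[C@H]1CC/C(C)=C/CO[Si](C)(C)C(C)(C)C | intermediate
26 | (4S,5R,9S,10R)-15-hydroxylabda-8(17),13E-dien-19-oic acid (isocupressic acid) | C=C1CC[C@@H]2[C@](C)(CCC[C@]2(C)C(=O)O)[C@H]1CC/C(C)=C/CO | intermediate
27 | hexadecanoyl chloride (palmitoyl chloride) | CCCCCCCCCCCCCCCC(=O)Cl | starting material
28 | (4S,5R,9S,10R)-15-(hexadecanoyloxy)labda-8(17),13E-dien-19-oic acid | C=C1CC[C@@H]2[C@](C)(CCC[C@]2(C)C(=O)O)[C@H]1CC/C(C)=C/COC(=O)CCCCCCCCCCCCCCC | target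

**Count and risks**

Total: 18 steps. Longest linear sequence: 15 steps (steps 1–10 and 14–18, from 1); the side-chain bromide takes 3 steps (11–13).

Steps most likely to fail:

1. Step 5. The cycloaddition may be too slow at a temperature the diene tolerates, so that a 1,5-hydrogen shift from the C20 methyl to C7 and oligomerisation of the ynoate take over, and the facial preference set by C4 may erode at 150 °C. Fallback: the same two bonds are made at low temperature with a more electrophilic dienophile one oxidation level lower. Diene 8 and but-2-ynal with Me2AlCl in CH2Cl2 at −78 to −20 °C should give the aldehyde tert-butyl (4S,10S)-11-oxo-12,13,14,15,16-pentanorlabda-5,8-dien-19-oate F1. Oxidation with NaClO2, NaH2PO4 and 2-methylbut-2-ene in t-BuOH–water would give the acid (4S,10S)-19-tert-butoxy-19-oxo-12,13,14,15,16-pentanorlabda-5,8-dien-11-oic acid F2. Esterification with Me3SiCHN2 in toluene–MeOH returns to 10.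

2. Step 7. Photoenolisation may stall because the dienol reverts to the conjugated ester by a thermal 1,5-hydrogen shift, secondary photoreactions may set in on long irradiation, or C9 may be protonated from the wrong face. Fallback: a ground-state deconjugation. Ester 11 is deprotonated with LiN(iPr)2 in THF–HMPA at −78 °C at the γ-methyl C17, which lies syn to the ester, to give the lithium dienolate F3. Kinetic quench with acetic acid at −78 °C protonates C9 from the α face and comes back at 13.

3. Step 1. Enantioselection may be poor because iodomethane is a small electrophile that the chiral ion pair discriminates less well than benzylic halides, and uncatalysed alkylation may compete. Fallback: a stoichiometric chiral auxiliary. Keto ester 1 is condensed with L-valine tert-butyl ester (BF3·OEt2 cat., benzene, reflux with water removal) to the enamine tert-butyl 2-{[(2S)-1-tert-butoxy-3-methyl-1-oxobutan-2-yl]amino}cyclohex-1-ene-1-carboxylate F4. LiN(iPr)2 in toluene at −78 °C gives the chelated lithio enamine F5. Methylation with MeI gives the imine tert-butyl (1S)-2-{[(2S)-1-tert-butoxy-3-methyl-1-oxobutan-2-yl]imino}-1-methylcyclohexane-1-carboxylate F6; the ligand on lithium (HMPA in toluene, or THF/1,3-dioxolane) reverses the facial preference and is chosen for the S sense. Hydrolysis with aqueous citric acid returns to 2 and frees the amino ester for reuse.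

**Further compounds**

F1 | step 5 | tert-butyl (4S,10S)-11-oxo-12,13,14,15,16-pentanorlabda-5,8-dien-19-oate | CC1=C(C=O)[C@@]2(C)CCC[C@](C)(C(=O)OC(C)(C)C)C2=CC1
F2 | step 5 | (4S,10S)-19-tert-butoxy-19-oxo-12,13,14,15,16-pentanorlabda-5,8-dien-11-oic acid | CC1=C(C(=O)O)[C@@]2(C)CCC[C@](C)(C(=O)OC(C)(C)C)C2=CC1
F3 | step 7 | lithium dienolate of 11 (C17=C8–C9=C11(OLi)OMe, tert-butyl ester at C19) | C=C1CC[C@@H]2[C@](C)(CCC[C@]2(C)C(=O)OC(C)(C)C)/C1=C(\OC)[O-].[Li+]
F4 | step 1 | tert-butyl 2-{[(2S)-1-tert-butoxy-3-methyl-1-oxobutan-2-yl]amino}cyclohex-1-ene-1-carboxylate | CC(C)[C@H](NC1=C(C(=O)OC(C)(C)C)CCCC1)C(=O)OC(C)(C)C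
F5 | step 1 | N-lithio derivative of enamine F4 | CC(C)[C@H]([N-]C1=C(C(=O)OC(C)(C)C)CCCC1)C(=O)OC(C)(C)C.[Li+]
F6 | step 1 | tert-butyl (1S)-2-{[(2S)-1-tert-butoxy-3-methyl-1-oxobutan-2-yl]imino}-1-methylcyclohexane-1-carboxylate | CC(C)[C@H](N=C1CCCC[C@]1(C)C(=O)OC(C)(C)C)C(=O)OC(C)(C)C
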